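The O1–C2 bond of ring C is the disconnection. Ring B arrives with its 3'-sulfate already in place (persulfate C–H oxidation), is joined to ring A by aldol condensation, and the C2–C3 chain is turned into a cyclic sulfate. The key step exploits the fact that O4' is para to C2 through C1' of ring B: acid unmasks the phenols, only the benzylic C2–O bond of the cyclic sulfate ionises, one of the two equivalent ring A hydroxyls closes ring C, and the sulfur remains on O3 as the 3-sulfate. Its precursor is a trans-4-aroyl-5-aryl-1,3,2-dioxathiolane 2,2-dioxide bearing MOM and Boc groups. Dehydrogenation then gives the achiral target.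

Key step: step 8

Assumption 1: the target has no stereocentre and no stereogenic double bond, so "single enantiomer" is read as the constitution shown; compounds 7 to 13 are racemic with one enantiomer drawn.
Assumption 2: sulfate monoesters are drawn as free acids, as in the target, but are carried as potassium or tetrabutylammonium salts; counter-ion changes belong to the work-up and are not counted as steps.

Step 1
Reactants: 1 4-hydroxybenzaldehyde
Product: 2 5-formyl-2-hydroxyphenyl hydrogen sulfate (potassium salt, then tetrabutylammonium salt)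
Conditions: K2S2O8 (1.0 equiv), 10% aq. KOH, 0 °C → rt, 24 h; pH 4–5, Et2O extraction of unreacted 1 (recycled); Bu4NHSO4, CH2Cl2 ion-pair extraction
Reagents that add atoms: potassium peroxodisulfate, [K+].[K+].[O-]S(=O)(=O)OOS(=O)(=O)[O-]
Why: Elbs persulfate oxidation, in which the phenoxide attacks the peroxide oxygen through a ring carbon; the para position is blocked by the formyl group and the two ortho C–H are equivalent, so the new oxygen should enter next to the free OH already as its sulfate ester, as is known for para-blocked phenols with electron-withdrawing groups.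

Step 2
Reactants: 3 1-(2,6-dihydroxy-4-methoxyphenyl)ethanone
Product: 4 1-[4-methoxy-2,6-bis(methoxymethoxy)phenyl]ethanone
Conditions: NaH (2.4 equiv), MOMCl (2.4 equiv), DMF, 0 °C → rt
Reagents that add atoms: chloromethyl methyl ether, COCCl
Why: Williamson-type O-alkylation (MOM ether formation) of both phenoxides, the sodium salts being needed to alkylate the carbonyl-chelated ortho hydroxyls, gives a ring A fragment that is stable to the alkali of the aldol step.

Step 3
Reactants: 2 5-formyl-2-hydroxyphenyl hydrogen sulfate; 4 1-[4-methoxy-2,6-bis(methoxymethoxy)phenyl]ethanone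
Product: 5 2-hydroxy-5-[(E)-3-[4-methoxy-2,6-bis(methoxymethoxy)phenyl]-3-oxoprop-1-enyl]phenyl hydrogen sulfate (chalcone with free 4-OH)
Conditions: KOH (50% aq.), EtOH, rt, 24–48 h; pH 6–7 (cold NaH2PO4); Bu4NHSO4, CH2Cl2
Reagents that add atoms: none
Why: Claisen–Schmidt condensation (crossed aldol, then E1cB dehydration) of the methyl ketone enolate with the non-enolisable aldehyde should give the conjugated E-alkene as the thermodynamic product, since aryl sulfate monoester anions and MOM acetals are inert to aqueous alkali.

Step 4
Reactants: 5 chalcone with free 4-OH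
Product: 6 2-(tert-butoxycarbonyloxy)-5-[(E)-3-[4-methoxy-2,6-bis(methoxymethoxy)phenyl]-3-oxoprop-1-enyl]phenyl hydrogen sulfate (tetrabutylammonium salt)
Conditions: Boc2O (1.3 equiv), Et3N, DMAP (cat.), CH2Cl2, 0 °C → rt
Reagents that add atoms: di-tert-butyl dicarbonate, CC(C)(C)OC(=O)OC(=O)OC(C)(C)C
Why: DMAP-catalysed acyl transfer to the only free phenol (carbonate formation), the sulfate monoanion being non-nucleophilic; the carbonate makes ring B electron-poor enough for the later benzylic cyclic sulfate to be isolable and is removed by the same acid as the MOM groups.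

Step 5
Reactants: 6 4-O-Boc chalcone
Product: 7 2-(tert-butoxycarbonyloxy)-5-[(1S*,2R*)-1,2-dihydroxy-3-[4-methoxy-2,6-bis(methoxymethoxy)phenyl]-3-oxopropyl]phenyl hydrogen sulfate (syn α,β-diol, racemic)
Conditions: OsO4 (2 mol%), NMO (1.5 equiv), citric acid (1 equiv), t-BuOH/H2O 1:1, rt; Na2SO3 quench
Reagents that add atoms: osmium tetroxide (catalytic oxygen carrier), O=[Os](=O)(=O)=O; N-methylmorpholine N-oxide, C[N+]1([O-])CCOCC1; water, O
Why: Upjohn dihydroxylation in its citric acid-accelerated form for electron-poor alkenes, in which suprafacial [3+2] addition of OsO4 to the E-enone sets both new stereocentres at once as the syn (αR*,βS*) diol, racemic because no chiral ligand is present, while the pH 4–5 medium leaves carbonate, acetals and aryl sulfate intact.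

Step 6
Reactants: 7 syn α,β-diol
Product: 8 trans-4-[4-methoxy-2,6-bis(methoxymethoxy)benzoyl]-5-[4-(tert-butoxycarbonyloxy)-3-(sulfooxy)phenyl]-1,3,2-dioxathiolane 2-oxide (aroyl carbon R*, aryl carbon S*; both sulfur epimers)
Conditions: SOCl2 (1.3 equiv), pyridine (3 equiv), CH2Cl2, −20 → 0 °C
Reagents that add atoms: thionyl chloride, O=S(Cl)Cl
Why: cyclic sulfite formation from a 1,2-diol with thionyl chloride and an amine base touches only the O–H bonds, so both carbons keep their configuration and the syn diol should give the trans ring as a pair of sulfur epimers that converge in the next step.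

Step 7
Reactants: 8 trans cyclic sulfite
Product: 9 trans-4-[4-methoxy-2,6-bis(methoxymethoxy)benzoyl]-5-[4-(tert-butoxycarbonyloxy)-3-(sulfooxy)phenyl]-1,3,2-dioxathiolane 2,2-dioxide (aroyl carbon R*, aryl carbon S*, racemic)
Conditions: RuCl3·xH2O (1 mol%), NaIO4 (1.3 equiv), EtOAc/MeCN/H2O, 0 °C, 15 min
Reagents that add atoms: sodium periodate, [Na+].[O-]I(=O)(=O)=O
Why: ruthenium tetroxide-catalysed oxidation of sulfur(IV) to sulfur(VI), the standard second half of the sulfite route to cyclic sulfates, is complete within minutes at 0 °C and so should outrun attack on the acylated trialkoxy ring A; it replaces direct sulfuryl transfer, which would chlorinate ring A (sulfuryl chloride) or need an alkoxide beside the acidic α-C–H (sulfonyldiimidazole).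

Step 8
Reactants: 9 trans cyclic sulfate
Product: 12 trans-dihydro derivative of the target (2R*,3R*; racemic; bis-tetrabutylammonium salt), via deprotected cyclic sulfate 10 (not isolated), via para-quinone methide 11 (not isolated)
Conditions: TFA/CH2Cl2 1:2 (anhydrous), 0 °C, 20–30 min; pour into cold aq. NaHCO3; Bu4NHSO4 ion-pair extraction or C18
Reagents that add atoms: none
Why: Proposed new method: TFA removes the two MOM acetals and the tert-butyl carbonate to give 10, whose freed 4'-OH, para to the benzylic carbon, drives heterolysis of the benzylic C–O bond of the cyclic sulfate, so that the alkyl sulfate stays on the α-carbon as the leaving group and the O-protonated quinone methide 11 is captured at its exocyclic carbon by one of the two equivalent ortho hydroxyls of ring A. The closest known reaction types are the acid-induced cyclisation of 2'-O-MOM chalcone epoxides to trans-dihydroflavonols and the opening of 1,2-cyclic sulfates at carbon by oxygen nucleophiles, where the sulfate monoester is normally hydrolysed afterwards instead of being kept. Ring C closes by 6-exo-trig attack of the phenol oxygen on the quinone methide carbon, which forms O1–C2 and restores the aromaticity of ring B. C3 keeps the configuration set in step 5 because its C–O bond is never broken, and C2 is re-formed under substrate control in the ring closure, where the reversible ionisation should settle on the trans isomer with the 2-aryl and 3-sulfate groups both equatorial. The step needs benzylic instead of α C–O cleavage and six- instead of five-membered closure, and both are secured because only the benzylic carbon is para-related to O4', whereas the α-carbon next to the ketone cannot ionise and is not displaced by a neutral phenol in acid. The aryl 3'-sulfate is the acid-sensitive bystander, which is the reason for the short, cold, anhydrous exposure and the bicarbonate quench; both stereocentres are erased in step 9, so a stereochemical leak here would not reach the target.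

Step 9
Reactants: 12 trans-dihydro derivative of the target
Product: 14 target, via C2 quinone methide 13 (not isolated)
Conditions: DDQ (1.2 equiv), 1,4-dioxane, 25 → 50 °C; C18; Dowex 50W (H+ form), H2O, 0 °C, freeze-dry at once (dipotassium salt as storage form)
Reagents that add atoms: none
Why: quinone dehydrogenation of a flavanone to a flavone, in which DDQ abstracts hydride from C2–H (benzylic, α to O1 and para-related to the free 4'-OH) and the resulting cation, drawn as quinone methide 13, loses the acidic C3–H to give the aromatic pyranone, erasing both stereocentres while the 3-O-sulfate blocks the over-oxidation typical of free flavonols.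

Compound list
1 | 4-hydroxybenzaldehyde | O=Cc1ccc(O)cc1 | starting material
2 | 5-formyl-2-hydroxyphenyl hydrogen sulfate | O=Cc1ccc(O)c(OS(=O)(=O)O)c1 | intermediate
3 | 1-(2,6-dihydroxy-4-methoxyphenyl)ethanone | CC(=O)c1c(O)cc(OC)cc1O | starting material
4 | 1-[4-methoxy-2,6-bis(methoxymethoxy)phenyl]ethanone | CC(=O)c1c(OCOC)cc(OC)cc1OCOC | intermediate
5 | 2-hydroxy-5-[(E)-3-[4-methoxy-2,6-bis(methoxymethoxy)phenyl]-3-oxoprop-1-enyl]phenyl hydrogen sulfate | COCOc1cc(OC)cc(OCOC)c1C(=O)/C=C/c1ccc(O)c(OS(=O)(=O)O)c1 | intermediate
6 | 2-(tert-butoxycarbonyloxy)-5-[(E)-3-[4-methoxy-2,6-bis(methoxymethoxy)phenyl]-3-oxoprop-1-enyl]phenyl hydrogen sulfate | COCOc1cc(OC)cc(OCOC)c1C(=O)/C=C/c1ccc(OC(=O)OC(C)(C)C)c(OS(=O)(=O)O)c1 | intermediate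
7 | 2-(tert-butoxycarbonyloxy)-5-[(1S*,2R*)-1,2-dihydroxy-3-[4-methoxy-2,6-bis(methoxymethoxy)phenyl]-3-oxopropyl]phenyl hydrogen sulfate (racemic) | COCOc1cc(OC)cc(OCOC)c1C(=O)[C@H](O)[C@@H](O)c1ccc(OC(=O)OC(C)(C)C)c(OS(=O)(=O)O)c1 | intermediate
8 | trans-4-aroyl-5-aryl-1,3,2-dioxathiolane 2-oxide from 7 (racemic, sulfur epimers) | COCOc1cc(OC)cc(OCOC)c1C(=O)[C@@H]1OS(=O)O[C@H]1c1ccc(OC(=O)OC(C)(C)C)c(OS(=O)(=O)O)c1 | intermediate
9 | trans-4-aroyl-5-aryl-1,3,2-dioxathiolane 2,2-dioxide (racemic) | COCOc1cc(OC)cc(OCOC)c1C(=O)[C@@H]1OS(=O)(=O)O[C@H]1c1ccc(OC(=O)OC(C)(C)C)c(OS(=O)(=O)O)c1 | intermediate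
10 | deprotected cyclic sulfate: trans-4-(2,6-dihydroxy-4-methoxybenzoyl)-5-[4-hydroxy-3-(sulfooxy)phenyl]-1,3,2-dioxathiolane 2,2-dioxide (not isolated) | Oc1cc(OC)cc(O)c1C(=O)[C@@H]1OS(=O)(=O)O[C@H]1c1ccc(O)c(OS(=O)(=O)O)c1 | intermediate
11 | para-quinone methide with α-sulfate, drawn neutral, O-protonated in TFA, exocyclic C=C geometry not defined (not isolated) | Oc1cc(OC)cc(O)c1C(=O)[C@H](OS(=O)(=O)O)C=C1C=CC(=O)C(OS(=O)(=O)O)=C1 | intermediate
12 | (2R*,3R*)-5-hydroxy-2-[4-hydroxy-3-(sulfooxy)phenyl]-7-methoxy-4-oxochroman-3-yl hydrogen sulfate (trans, racemic) | COc1cc(O)c2C(=O)[C@H](OS(=O)(=O)O)[C@H](Oc2c1)c1ccc(O)c(OS(=O)(=O)O)c1 | intermediate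
13 | C2 quinone methide of 12 after hydride loss, drawn neutral, exocyclic C=C geometry not defined (not isolated) | COc1cc(O)c2C(=O)[C@H](OS(=O)(=O)O)C(Oc2c1)=C1C=CC(=O)C(OS(=O)(=O)O)=C1 | intermediate
14 | 5-hydroxy-2-[4-hydroxy-3-(sulfooxy)phenyl]-7-methoxy-4-oxo-4H-chromen-3-yl hydrogen sulfate | COc1cc(O)c2c(=O)c(OS(=O)(=O)O)c(-c3ccc(O)c(OS(=O)(=O)O)c3)oc2c1 | target

Total step count: 9. Longest linear sequence: 8 steps (1 → 2 → 5 → 6 → 7 → 8 → 9 → 12 → 14).

Steps most likely to fail

Step 8 (key step, proposed new method). Three processes may defeat it: acid solvolysis of the aryl 3'-sulfate before deprotection and closure are complete, C-alkylation of ring A by the liberated methoxymethyl and tert-butyl cations, and interception of the benzylic cation by trifluoroacetate or by proton loss instead of ring closure. The fallback uses known chemistry, sets out from chalcone 5 and returns at 12. The free phenol of 5 is benzylated (BnBr, K2CO3, DMF) to the 4-O-benzyl chalcone F1. Alkaline hydrogen peroxide (Weitz–Scheffer epoxidation) converts it into the trans-epoxide F2. Brief acid treatment (cold TFA in CH2Cl2 instead of hot methanolic HCl, to spare the aryl sulfate) removes the MOM groups, and the freed 2'-OH opens the epoxide at the benzylic carbon, the established route from 2'-O-MOM chalcone epoxides to trans-dihydroflavonols, to give the 4'-O-benzyl trans-dihydroflavonol F3 with a free 3-OH. This secondary alcohol is sulfated with SO3·pyridine in pyridine/DMF, the chelated 5-OH being unreactive and the 4'-oxygen masked, to give the 3-O-sulfate F4. Hydrogenolysis of the benzyl ether (H2, Pd/C, MeOH/EtOAc) then gives 12.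

Step 7. RuO4 may attack the electron-rich ring A or the acetal methylene groups in competition with sulfur oxidation, and the benzylic C–O bond may ionise in the aqueous medium. The fallback sets out from diol 7 and returns at cyclic sulfate 9 without any oxidant, by direct sulfur(VI) transfer: the diol is deprotonated twice at −78 °C (LiHMDS, THF) and the dialkoxide is treated with 1,1'-sulfonyldiimidazole (−78 → −30 °C), a known way to close cyclic sulfates. This fallback passes through no new compound (F0).

Step 9. Hydride abstraction may be slow because the C2 cation is destabilised by the neighbouring sulfate and carbonyl, so that the heating then required causes loss of sulfate or over-oxidation of the ring B phenol. The fallback sets out from 12 and returns at 14, and replaces hydride abstraction by an enol-based dehydrogenation. Treatment of 12 with TMSOTf/Et3N in CH2Cl2 gives the 4-silyl enol ether with silylated 5-O and 4'-O, the tris-trimethylsilyl derivative F5. Saegusa–Ito oxidation of F5 (Pd(OAc)2, MeCN, rt) introduces the C2–C3 double bond, and aqueous work-up removes the aryl silyl ethers to give 14.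

Further compounds
F1 | step 8 | 2-(benzyloxy)-5-[(E)-3-[4-methoxy-2,6-bis(methoxymethoxy)phenyl]-3-oxoprop-1-enyl]phenyl hydrogen sulfate | COCOc1cc(OC)cc(OCOC)c1C(=O)/C=C/c1ccc(OCc2ccccc2)c(OS(=O)(=O)O)c1
F2 | step 8 | trans-epoxide of F1 (aroyl carbon R*, aryl carbon S*, racemic) | COCOc1cc(OC)cc(OCOC)c1C(=O)[C@@H]1O[C@H]1c1ccc(OCc2ccccc2)c(OS(=O)(=O)O)c1
F3 | step 8 | (2R*,3R*)-2-(benzyloxy)-5-(3,5-dihydroxy-7-methoxy-4-oxochroman-2-yl)phenyl hydrogen sulfate (trans, racemic) | COc1cc(O)c2C(=O)[C@H](O)[C@H](Oc2c1)c1ccc(OCc3ccccc3)c(OS(=O)(=O)O)c1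
F4 | step 8 | (2R*,3R*)-2-[4-(benzyloxy)-3-(sulfooxy)phenyl]-5-hydroxy-7-methoxy-4-oxochroman-3-yl hydrogen sulfate (trans, racemic) | COc1cc(O)c2C(=O)[C@H](OS(=O)(=O)O)[C@H](Oc2c1)c1ccc(OCc3ccccc3)c(OS(=O)(=O)O)c1
F0 | step 7 | none | none
F5 | step 9 | 7-methoxy-4,5-bis(trimethylsilyloxy)-2-[3-(sulfooxy)-4-(trimethylsilyloxy)phenyl]-2H-chromen-3-yl hydrogen sulfate (racemic) | COc1cc(O[Si](C)(C)C)c2C(O[Si](C)(C)C)=C(OS(=O)(=O)O)[C@H](Oc2c1)c1ccc(O[Si](C)(C)C)c(OS(=O)(=O)O)c1
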